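## Retrosynthetic overview

1. Halves: 1 + 2 (via ketone 3) give the phenol half 4; 5 + 6 (via ketone 7) give isoflavone 8, which is chlorinated to 9.
2. Key disconnection: the diaryl ether C–O bond (O-3' of the daidzein half to C-4' of the chlorogenistein half), made late from phenol 4 and aryl bromide 9 to give tetramethyl ether 10.
3. Last operation: cleavage of the four O-methyl groups of 10 gives 11 (the target).
4. Ring order: the two pyranone rings are closed first and separately (steps 1 and 2), each on a bought benzene ring by C-acylation, C1 insertion and O1–C2 closure; no ring is formed after the union.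
5. The chlorine is placed by SEAr at C8 of 8 before the union.

Assumption: the SMILES contains no stereocentre and no hindered axis, so the target is achiral and no stereocontrol is needed.

## Route

Step 1
Reactants: 1 3-methoxyphenol; 2 2-(3-hydroxy-4-methoxyphenyl)acetic acid
Product: 4 3-(3-hydroxy-4-methoxyphenyl)-7-methoxy-4H-chromen-4-one, via deoxybenzoin 3 (not isolated)
Conditions: BF3·OEt2 (as solvent), 85 °C; then DMF, MsCl, 75 °C; H2O
Reagents that add atoms: N,N-dimethylformamide CN(C)C=O
Why: BF3 promotes Friedel–Crafts/Fries-type C-acylation of 1 ortho to its OH and para to its OMe (product held as a BF2 chelate), and the activated CH2 of 3 is then C-formylated by the DMF/MsCl Vilsmeier-type reagent and closes by O–C2 cyclodehydration (one-pot deoxybenzoin isoflavone synthesis), the B-ring phenol being tolerated under these acidic conditions.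

Step 2
Reactants: 5 3,5-dimethoxyphenol; 6 2-(4-bromophenyl)acetic acid
Product: 8 3-(4-bromophenyl)-5,7-dimethoxy-4H-chromen-4-one, via bromo deoxybenzoin 7 (not isolated)
Conditions: BF3·OEt2 (as solvent), 85 °C; then DMF, MsCl, 75 °C; H2O
Reagents that add atoms: N,N-dimethylformamide CN(C)C=O
Why: the same BF3-mediated ortho C-acylation and Vilsmeier-type formylation/cyclodehydration apply, the two positions ortho to the OH of 5 being equivalent, the single OH fixing the 5,7-dimethoxy pattern and the aryl bromide being inert.

Step 3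
Reactants: 8 3-(4-bromophenyl)-5,7-dimethoxy-4H-chromen-4-one
Product: 9 3-(4-bromophenyl)-8-chloro-5,7-dimethoxy-4H-chromen-4-one
Conditions: NCS (1.05 equiv), DMF, 0 °C → rt
Reagents that add atoms: N-chlorosuccinimide O=C1CCC(=O)N1Cl
Why: in this electrophilic aromatic chlorination (SEAr) only the 5,7-dimethoxy A ring is activated (the bromophenyl ring and the pyranone C2–H are not), and C8, para to the 5-OMe and flanked by a single OMe, should react ahead of C6, which lies between two OMe groups, as I expect for halogenation of 5,7-di-O-alkylchromones, with 1.05 equiv limiting 6,8-dichlorination.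

Step 4
Reactants: 4 3-(3-hydroxy-4-methoxyphenyl)-7-methoxy-4H-chromen-4-one; 9 3-(4-bromophenyl)-8-chloro-5,7-dimethoxy-4H-chromen-4-one
Product: 10 8-chloro-5,7-dimethoxy-3-{4-[2-methoxy-5-(7-methoxy-4-oxo-4H-chromen-3-yl)phenoxy]phenyl}-4H-chromen-4-one
Conditions: 4 (1.2 equiv), NaOTMS (1.5 equiv), CuI (10 mol %), bulky N1,N2-diarylbenzene-1,2-diamine ligand (12 mol %), DMSO, rt → 40 °C, N2
Reagents that add atoms: none
Why: Proposed new method: room-temperature Ullmann-type diaryl-ether coupling under an anionic N1,N2-diarylbenzene-1,2-diamine/Cu(I) catalyst, a system that to my knowledge has been used only with N–H nucleophiles and aliphatic alcohols and not with phenoxides, in which the amido-ligated, electron-rich Cu(I) should add the unhindered Ar–Br of 9 at room temperature (rate-limiting and independent of the nucleophile, the di-ortho-substituted, electron-rich C8–Cl staying untouched), bromide is exchanged for the sodium phenoxide of 4 on Cu(III) and C–O reductive elimination releases 10, the excess NaOTMS keeping every phenol deprotonated so that ArOH (more acidic than the ligand N–H) cannot protonate and switch off the ligand, and the mild, weakly nucleophilic base sparing both chromone rings; closest known reaction type: Cu-catalysed Ullmann O-arylation of phenols with aryl halides at 90–120 °C.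

Step 5
Reactants: 10 8-chloro-5,7-dimethoxy-3-{4-[2-methoxy-5-(7-methoxy-4-oxo-4H-chromen-3-yl)phenoxy]phenyl}-4H-chromen-4-one
Product: 11 8-chloro-5,7-dihydroxy-3-{4-[2-hydroxy-5-(7-hydroxy-4-oxo-4H-chromen-3-yl)phenoxy]phenyl}-4H-chromen-4-one (bisoflavolin L)
Conditions: BBr3 (12 equiv), CH2Cl2, −78 °C → 40 °C; then H2O
Reagents that add atoms: none
Why: in this Lewis-acid ether cleavage BBr3 binds each ArO–Me oxygen and bromide removes the methyl group by SN2 (the 5-OMe peri to C=O first, the two 7-OMe last, hence excess reagent and warming), while the diaryl ether, the aryl chloride and the chromone rings are inert to BBr3 and aqueous work-up frees the four phenols.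

## Compound list

1 | 3-methoxyphenol | COc1cccc(O)c1 | starting material
2 | 2-(3-hydroxy-4-methoxyphenyl)acetic acid | COc1ccc(CC(=O)O)cc1O | starting material
3 | 1-(2-hydroxy-4-methoxyphenyl)-2-(3-hydroxy-4-methoxyphenyl)ethan-1-one | COc1ccc(C(=O)Cc2ccc(OC)c(O)c2)c(O)c1 | intermediate
4 | 3-(3-hydroxy-4-methoxyphenyl)-7-methoxy-4H-chromen-4-one | O=c1c(-c2ccc(OC)c(O)c2)coc2cc(OC)ccc12 | intermediate
5 | 3,5-dimethoxyphenol | COc1cc(O)cc(OC)c1 | starting material
6 | 2-(4-bromophenyl)acetic acid | OC(=O)Cc1ccc(Br)cc1 | starting material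
7 | 2-(4-bromophenyl)-1-(2-hydroxy-4,6-dimethoxyphenyl)ethan-1-one | COc1cc(O)c(C(=O)Cc2ccc(Br)cc2)c(OC)c1 | intermediate
8 | 3-(4-bromophenyl)-5,7-dimethoxy-4H-chromen-4-one | O=c1c(-c2ccc(Br)cc2)coc2cc(OC)cc(OC)c12 | intermediate
9 | 3-(4-bromophenyl)-8-chloro-5,7-dimethoxy-4H-chromen-4-one | O=c1c(-c2ccc(Br)cc2)coc2c(Cl)c(OC)cc(OC)c12 | intermediate
10 | 8-chloro-5,7-dimethoxy-3-{4-[2-methoxy-5-(7-methoxy-4-oxo-4H-chromen-3-yl)phenoxy]phenyl}-4H-chromen-4-one | O=c1c(-c2ccc(OC)c(Oc3ccc(-c4coc5c(Cl)c(OC)cc(OC)c5c4=O)cc3)c2)coc2cc(OC)ccc12 | intermediate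
11 | 8-chloro-5,7-dihydroxy-3-{4-[2-hydroxy-5-(7-hydroxy-4-oxo-4H-chromen-3-yl)phenoxy]phenyl}-4H-chromen-4-one (bisoflavolin L) | O=c1c(-c2ccc(O)c(Oc3ccc(-c4coc5c(Cl)c(O)cc(O)c5c4=O)cc3)c2)coc2cc(O)ccc12 | target

## Step count and risks

Total step count: 5. Longest linear sequence: 4 steps (steps 2, 3, 4, 5, from 5 and 6 to 11).

**Step 4 (the proposed new coupling).** The phenoxide may bind copper as an unreactive cuprate, or the ligand may be N-arylated before turnover, so the coupling could stall. The fallback uses known chemistry and reverses the polarity of the aryl partner. It sets out from 9: Miyaura borylation (B2pin2, Pd(dppf)Cl2, KOAc, dioxane, 90 °C; reaction at C–Br only) gives 8-chloro-5,7-dimethoxy-3-[4-(4,4,5,5-tetramethyl-1,3,2-dioxaborolan-2-yl)phenyl]-4H-chromen-4-one F1. F1 is then joined to phenol 4 by Chan–Lam–Evans oxidative etherification (Cu(OAc)2, Et3N, B(OH)3, 4 Å MS, MeCN, 70 °C, air), which comes back to the route at 10.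

**Step 3 (C8 versus C6 chlorination).** Some 6-chloro isomer or 6,8-dichloride may form and be hard to separate; the site can be checked by NOE, since H-6 of 9 sees both OMe groups. The fallback places the chlorine before the ring is built, so that ring closure fixes its position. It sets out from 5: amine-catalysed ortho-selective chlorination (SO2Cl2, cat. 2,2,6,6-tetramethylpiperidine, toluene) gives 2-chloro-3,5-dimethoxyphenol F2, and the symmetric 4-chloro isomer is removed by chromatography. F2 and 6 under the conditions of step 2 pass through 2-(4-bromophenyl)-1-(3-chloro-2-hydroxy-4,6-dimethoxyphenyl)ethan-1-one F3. Its only free OH lies next to the chlorine, so cyclisation can only give the 8-chloro compound, and the fallback comes back to the route at 9.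

**Step 1 (site of acylation of 3-methoxyphenol).** Acylation para to the OH would give a 4-hydroxy-2-methoxy ketone that cannot cyclise and lowers the yield. The fallback uses a phenol whose acylation site is unambiguous and then differentiates the hydroxyls by acidity. It sets out from 2: with resorcinol (Oc1cccc(O)c1) in place of 1 under the same one-pot conditions, C4-acylation gives 1-(2,4-dihydroxyphenyl)-2-(3-hydroxy-4-methoxyphenyl)ethan-1-one F4. Ring closure then gives 7-hydroxy-3-(3-hydroxy-4-methoxyphenyl)-4H-chromen-4-one F5 (calycosin). Selective 7-O-methylation (MeI 1.05 equiv, K2CO3 1.0 equiv, acetone, rt), in which the vinylogous-acid 7-OH reacts ahead of the ordinary 3'-OH, comes back to the route at 4.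

## Further compounds

F1 | step 4 | 8-chloro-5,7-dimethoxy-3-[4-(4,4,5,5-tetramethyl-1,3,2-dioxaborolan-2-yl)phenyl]-4H-chromen-4-one | O=c1c(-c2ccc(B3OC(C)(C)C(C)(C)O3)cc2)coc2c(Cl)c(OC)cc(OC)c12
F2 | step 3 | 2-chloro-3,5-dimethoxyphenol | COc1cc(O)c(Cl)c(OC)c1
F3 | step 3 | 2-(4-bromophenyl)-1-(3-chloro-2-hydroxy-4,6-dimethoxyphenyl)ethan-1-one | COc1cc(OC)c(C(=O)Cc2ccc(Br)cc2)c(O)c1Cl
F4 | step 1 | 1-(2,4-dihydroxyphenyl)-2-(3-hydroxy-4-methoxyphenyl)ethan-1-one | COc1ccc(CC(=O)c2ccc(O)cc2O)cc1O
F5 | step 1 | 7-hydroxy-3-(3-hydroxy-4-methoxyphenyl)-4H-chromen-4-one | O=c1c(-c2ccc(OC)c(O)c2)coc2cc(O)ccc12
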